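**Strategy.** Everything rests on cutting the bond between C1 of the benzene ring (para to the phenolic oxygen) and the benzylic carbon that carries the methyl group and the enoate oxygen. Because that carbon is an α-acyloxyethyl unit, a chiral nickel catalyst under reducing conditions can join an aryl iodide to a racemic 1-chloroethyl ester that already contains the complete (Z)-4-acetoxy-2-methylbut-2-enoate, forming the aryl–carbon bond and the (S)-centre in one operation, with no ring closed. The precursors are the O-TBS-protected 2-hydroxy-5-iodophenyl 2-methylprop-1-enyl ketone and the racemic chloroethyl ester; buffered desilylation then releases the target.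

Key step: step 8

Remark: the sense of induction of a new nickel–ligand–substrate combination cannot be predicted reliably; it is assumed that the ligand antipode leading to the (S)-ester is fixed in the first experiments, both antipodes being accessible.

Step 1
Reactants: 1 5-iodosalicylaldehyde
Product: 2 2-(tert-butyldimethylsilyloxy)-5-iodobenzaldehyde
Conditions: TBSCl (1.2 equiv), imidazole (2.5 equiv), DMF, rt
Reagents that add atoms: tert-butyldimethylsilyl chloride, CC(C)(C)[Si](C)(C)Cl
Why: Imidazole-mediated silylation of a phenol; capping the phenol first means that neither an ortho-hydroxybenzylic allylic alcohol (prone to ortho-quinone-methide/chromene formation) nor a free 2'-hydroxyaryl enone (prone to oxa-Michael closure to a chroman-4-one) is ever handled.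

Step 2
Reactants: 2 2-(tert-butyldimethylsilyloxy)-5-iodobenzaldehyde; 3 2-methylprop-1-enylmagnesium bromide
Product: 4 racemic 1-[2-(tert-butyldimethylsilyloxy)-5-iodophenyl]-3-methylbut-2-en-1-ol
Conditions: 3 (1.2 equiv), THF, −78 °C; quench at −78 °C with pH 7 phosphate buffer
Reagents that add atoms: none
Why: Grignard 1,2-addition of an alkenylmagnesium halide to an aromatic aldehyde at low temperature, where iodine–magnesium exchange at the aryl iodide and O-to-O silyl migration in the magnesium alkoxide should both be slow; the carbinol centre is racemic and is erased in step 3.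

Step 3
Reactants: 4 racemic 1-[2-(tert-butyldimethylsilyloxy)-5-iodophenyl]-3-methylbut-2-en-1-ol
Product: 5 1-[2-(tert-butyldimethylsilyloxy)-5-iodophenyl]-3-methylbut-2-en-1-one
Conditions: activated MnO2 (15 equiv), CH2Cl2, rt
Reagents that add atoms: none
Why: MnO2 oxidation of a doubly activated (benzylic and allylic) secondary alcohol to the aryl enone under neutral conditions that should leave the aryl silyl ether and the C–I bond untouched.

Step 4
Reactants: 6 but-2-yn-1-ol
Product: 8 (Z)-3-iodobut-2-en-1-ol, via cyclic sodium alkenylalanate 7 (not isolated)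
Conditions: Red-Al (1.5 equiv), THF, 0 °C → rt; then I2, THF, −78 → 0 °C; aq. Rochelle salt/Na2S2O3 work-up
Reagents that add atoms: iodine, II
Why: Hydroxyl-directed trans-hydroalumination of the propargylic alcohol places hydride on C2 and aluminium on C3 within a five-membered oxa-aluminacycle, and iodinolysis of the C–Al bond with retention gives the (Z)-vinyl iodide, which fixes the olefin geometry of the later enoate (Red-Al reduction/iodination).

Step 5
Reactants: 8 (Z)-3-iodobut-2-en-1-ol
Product: 9 (Z)-3-iodobut-2-enyl acetate
Conditions: Ac2O, pyridine, DMAP (cat.), CH2Cl2, 0 °C → rt, dark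
Reagents that add atoms: acetic anhydride, CC(=O)OC(C)=O
Why: Routine DMAP-catalysed O-acetylation of a primary allylic alcohol, placed before the carboxyl carbon is introduced so that a free Z-γ-hydroxy acid, which would close to the butenolide, never exists.

Step 6
Reactants: 9 (Z)-3-iodobut-2-enyl acetate
Product: 10 (Z)-4-acetoxy-2-methylbut-2-enoic acid
Conditions: Pd(OAc)2 (5 mol %), PPh3 (10 mol %), CO (1 atm), KOAc (3 equiv), DMF/H2O (10:1), rt, dark; cold aq. citric acid work-up
Reagents that add atoms: carbon monoxide, [C-]#[O+]; water, O
Why: Palladium-catalysed hydroxycarbonylation of an alkenyl iodide (oxidative addition with retention of geometry, CO insertion, capture of the acyl-palladium by acetate/water) should give the (Z)-acid, since the vinyl C–I bond reacts far faster than the allylic acetate under CO at room temperature and an acetate base cannot cleave the ester.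

Step 7
Reactants: 10 (Z)-4-acetoxy-2-methylbut-2-enoic acid; 11 1-bromo-1-chloroethane
Product: 13 racemic 1-chloroethyl (Z)-4-acetoxy-2-methylbut-2-enoate, via cesium carboxylate 12 (not isolated)
Conditions: Cs2CO3 (1.0 equiv), dry DMF, 4 Å MS, 0 °C; then 11 (5 equiv), rt, dark
Reagents that add atoms: none
Why: O-Alkylation of the cesium carboxylate by SN2 displacement of bromide, the better leaving group of the geminal dihalide, which is used in large excess to suppress the ethylidene diester; the acyl carbon is never activated, so the Z geometry and the acetate are not at risk, and the chloro-bearing carbon is formed racemic.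

Step 8
Reactants: 5 1-[2-(tert-butyldimethylsilyloxy)-5-iodophenyl]-3-methylbut-2-en-1-one; 13 racemic 1-chloroethyl (Z)-4-acetoxy-2-methylbut-2-enoate
Product: 14 (S)-1-[4-(tert-butyldimethylsilyloxy)-3-(3-methylbut-2-enoyl)phenyl]ethyl (Z)-4-acetoxy-2-methylbut-2-enoate
Conditions: 5 (1.0 equiv), 13 (1.5 equiv), NiBr2·glyme (10 mol %), chiral bis(oxazoline) L* [2,2'-(cyclopropane-1,1-diyl)bis(3a,8a-dihydro-8H-indeno[1,2-d]oxazole), single enantiomer, 12 mol %], Mn0 powder (3 equiv), DMA, 0 °C → rt, Ar
Reagents that add atoms: none
Why: Proposed new method: L*Ni(0) inserts into the aryl C–I bond of 5, a nickel(I) species removes the chlorine atom from (R)- and (S)-13 alike so that both funnel into one flat 1-acyloxyethyl radical stabilised by the adjacent oxygen, the chiral aryl–Ni(II) complex traps this radical, and reductive elimination from Ni(III) forms the aryl–C bond while Mn0 returns nickel to its low-valent state. The closest known reaction types are nickel/bis(oxazoline)-catalysed enantioconvergent couplings of racemic 1-haloalkyl carboxylates with organozinc reagents and nickel-catalysed asymmetric reductive arylations of α-heteroatom- or α-aryl-substituted secondary alkyl chlorides with aryl iodides. No ring is closed in this step. The one new stereocentre, the benzylic carbon, is set as (S) by the C2-symmetric ligand on nickel during radical capture and reductive elimination, assisted by coordination of the ester carbonyl to nickel. The step needs cross-selectivity over homocoupling and chemoselectivity for the C–I and C–Cl bonds over the allylic acetate and the enone: the first is secured by the different activation modes of an sp2 iodide (two-electron oxidative addition) and an activated sp3 chloride (halogen abstraction), the second by the much faster oxidative addition of the aryl iodide, the electron-poor character of the acetoxy-enoate and the β,β-dimethyl substitution that shields the enone. Since the medium is neither basic nor acyl-activating and only weakly Lewis acidic, the silyl ether, the acetate, the Z-olefin and the newly formed benzylic ester should pass through unchanged.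

Step 9
Reactants: 14 (S)-1-[4-(tert-butyldimethylsilyloxy)-3-(3-methylbut-2-enoyl)phenyl]ethyl (Z)-4-acetoxy-2-methylbut-2-enoate
Product: 15 (S)-1-[4-hydroxy-3-(3-methylbut-2-enoyl)phenyl]ethyl (Z)-4-acetoxy-2-methylbut-2-enoate
Conditions: HF·pyridine, excess pyridine, THF, 0 °C; pH 7 buffer work-up
Reagents that add atoms: none
Why: Fluoride cleavage of the aryl silyl ether under buffered, mildly acidic conditions releases the phenol in protonated form, so neither para-quinone-methide ionisation of the benzylic ester (loss of configuration) nor oxa-Michael closure onto the enone should be triggered, and the esters and the Z-olefin are inert (desilylation).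

**Compound list**

1 | 5-iodosalicylaldehyde | O=Cc1cc(I)ccc1O | starting material
2 | 2-(tert-butyldimethylsilyloxy)-5-iodobenzaldehyde | CC(C)(C)[Si](C)(C)Oc1ccc(I)cc1C=O | intermediate
3 | 2-methylprop-1-enylmagnesium bromide | CC(C)=C[Mg]Br | starting material
4 | racemic 1-[2-(tert-butyldimethylsilyloxy)-5-iodophenyl]-3-methylbut-2-en-1-ol | CC(C)=CC(O)c1cc(I)ccc1O[Si](C)(C)C(C)(C)C | intermediate
5 | 1-[2-(tert-butyldimethylsilyloxy)-5-iodophenyl]-3-methylbut-2-en-1-one | CC(C)=CC(=O)c1cc(I)ccc1O[Si](C)(C)C(C)(C)C | intermediate
6 | but-2-yn-1-ol | CC#CCO | starting material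
7 | cyclic sodium alkenylalanate (sodium 2,2-bis(2-methoxyethoxy)-3-methyl-2,5-dihydro-1,2-oxaaluminol-2-uide; not isolated) | CC1=CCO[Al-]1(OCCOC)OCCOC.[Na+] | intermediate
8 | (Z)-3-iodobut-2-en-1-ol | C/C(I)=C/CO | intermediate
9 | (Z)-3-iodobut-2-enyl acetate | CC(=O)OC/C=C(/C)I | intermediate
10 | (Z)-4-acetoxy-2-methylbut-2-enoic acid | CC(=O)OC/C=C(/C)C(=O)O | intermediate
11 | 1-bromo-1-chloroethane | CC(Cl)Br | starting material
12 | cesium (Z)-4-acetoxy-2-methylbut-2-enoate (not isolated) | CC(=O)OC/C=C(/C)C(=O)[O-].[Cs+] | intermediate
13 | racemic 1-chloroethyl (Z)-4-acetoxy-2-methylbut-2-enoate | CC(=O)OC/C=C(/C)C(=O)OC(C)Cl | intermediate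
14 | (S)-1-[4-(tert-butyldimethylsilyloxy)-3-(3-methylbut-2-enoyl)phenyl]ethyl (Z)-4-acetoxy-2-methylbut-2-enoate | CC(=O)OC/C=C(/C)C(=O)O[C@@H](C)c1ccc(O[Si](C)(C)C(C)(C)C)c(C(=O)C=C(C)C)c1 | intermediate
15 | (S)-1-[4-hydroxy-3-(3-methylbut-2-enoyl)phenyl]ethyl (Z)-4-acetoxy-2-methylbut-2-enoate | CC(=O)OC/C=C(/C)C(=O)O[C@@H](C)c1ccc(O)c(C(=O)C=C(C)C)c1 | target

**Summary**

Total step count: 9. Longest linear sequence: 6 steps (6 → 8 → 9 → 10 → 13 → 14 → 15, steps 4–9); the aryl branch (steps 1–3) joins at step 8.

**Steps most likely to fail**

Step 8 (proposed new method). The nickel cycle may be diverted into homocoupling of either partner or into oxidative addition at the allylic acetate, or the facial control at the benzylic carbon may be insufficient. The fallback uses known chemistry, sets out from 5 and returns to the route at 14. Stille coupling of 5 with tributyl(1-ethoxyvinyl)stannane (Pd(PPh3)4, toluene, 90 °C) would give the enol ether 1-[2-(tert-butyldimethylsilyloxy)-5-(1-ethoxyvinyl)phenyl]-3-methylbut-2-en-1-one F1. Brief treatment with dilute aqueous HCl in THF should hydrolyse it to the methyl ketone 1-[5-acetyl-2-(tert-butyldimethylsilyloxy)phenyl]-3-methylbut-2-en-1-one F2. Noyori asymmetric transfer hydrogenation (RuCl[(R,R)-TsDPEN](p-cymene), HCO2H/Et3N) is expected to reduce the unhindered acetyl group in preference to the ortho-substituted, cross-conjugated enone carbonyl and give (R)-1-[2-(tert-butyldimethylsilyloxy)-5-(1-hydroxyethyl)phenyl]-3-methylbut-2-en-1-one F3. Mitsunobu esterification of this alcohol with acid 10 (PPh3, DIAD, toluene, −20 °C) proceeds with inversion and without activation of the acyl carbon, so it should deliver the (S)-ester 14 with the Z-enoate intact.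

Step 6. Palladium(0) may ionise the allylic acetate, or the acetate may be lost and the chain may then close to the butenolide. The fallback sets out from 8 and returns at 10. Silylation of 8 (TBSCl, imidazole, DMF) would give (Z)-tert-butyl[(3-iodobut-2-en-1-yl)oxy]dimethylsilane F4. Iodine–lithium exchange (t-BuLi, 2 equiv, Et2O, −78 °C) would form the alkenyllithium [4-(tert-butyldimethylsilyloxy)but-2-en-2-yl]lithium F5 with retention of geometry, and trapping with Boc2O would give tert-butyl (Z)-4-(tert-butyldimethylsilyloxy)-2-methylbut-2-enoate F6. Desilylation with HF·pyridine/pyridine at 0 °C would give tert-butyl (Z)-4-hydroxy-2-methylbut-2-enoate F7, whose bulky ester resists lactonisation. It would be acetylated at once (Ac2O, pyridine, DMAP) to tert-butyl (Z)-4-acetoxy-2-methylbut-2-enoate F8, and TFA in CH2Cl2 at 0 °C would cleave the tert-butyl ester to acid 10.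

Step 7. The alkylation by the hindered geminal dihalide may be sluggish, a second displacement may lead on to the ethylidene diester, or the chloroethyl ester may hydrolyse during isolation. The fallback sets out from 10 and returns at 13. Under neutral conditions with 1-chloro-N,N,2-trimethylprop-1-enylamine (Ghosez reagent, CH2Cl2, 0 °C) the acid would be converted into (Z)-4-acetoxy-2-methylbut-2-enoyl chloride F9. Zinc chloride-catalysed addition of this acyl chloride to acetaldehyde (cat. ZnCl2, CH2Cl2, −20 °C), the classical route to 1-chloroalkyl esters, would give 13.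

**Further compounds**

F1 | step 8 | 1-[2-(tert-butyldimethylsilyloxy)-5-(1-ethoxyvinyl)phenyl]-3-methylbut-2-en-1-one | C=C(OCC)c1ccc(O[Si](C)(C)C(C)(C)C)c(C(=O)C=C(C)C)c1
F2 | step 8 | 1-[5-acetyl-2-(tert-butyldimethylsilyloxy)phenyl]-3-methylbut-2-en-1-one | CC(=O)c1ccc(O[Si](C)(C)C(C)(C)C)c(C(=O)C=C(C)C)c1
F3 | step 8 | (R)-1-[2-(tert-butyldimethylsilyloxy)-5-(1-hydroxyethyl)phenyl]-3-methylbut-2-en-1-one | O[C@H](C)c1ccc(O[Si](C)(C)C(C)(C)C)c(C(=O)C=C(C)C)c1
F4 | step 6 | (Z)-tert-butyl[(3-iodobut-2-en-1-yl)oxy]dimethylsilane | C/C(I)=C/CO[Si](C)(C)C(C)(C)C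
F5 | step 6 | [4-(tert-butyldimethylsilyloxy)but-2-en-2-yl]lithium (Li cis to CH2OSi) | C/C([Li])=C/CO[Si](C)(C)C(C)(C)C
F6 | step 6 | tert-butyl (Z)-4-(tert-butyldimethylsilyloxy)-2-methylbut-2-enoate | CC(C)(C)[Si](C)(C)OC/C=C(/C)C(=O)OC(C)(C)C
F7 | step 6 | tert-butyl (Z)-4-hydroxy-2-methylbut-2-enoate | OC/C=C(/C)C(=O)OC(C)(C)C
F8 | step 6 | tert-butyl (Z)-4-acetoxy-2-methylbut-2-enoate | CC(=O)OC/C=C(/C)C(=O)OC(C)(C)C
F9 | step 7 | (Z)-4-acetoxy-2-methylbut-2-enoyl chloride | CC(=O)OC/C=C(/C)C(=O)Cl
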